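Retrosynthetic overview
- The route rests on the cyclopentane C13–C17 (numbering from the ester carbon C1). Its C13–C17 bond and the C18–Cl bond stand anti across what was a (17Z)-alkene, and C13 has oxygen on its neighbour C14. This is the pattern left when an alkene attacks a C13 cation and chloride caps C18.
- Late disconnections: the three Z alkenes go back to a skipped 5,8,11-triyne (one Lindlar reduction), C10–C11 to a ring-bound terminal alkyne plus a C1–C10 propargylic halide (copper coupling), and the C14/C15 oxirane to the cis-diol (closed with retention).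
- Key disconnection: C13–C17 and C18–Cl together, back to the Co2(CO)6 complex of a trans-13,14-epoxy-11-yne carrying a 15-silyloxy group and the (17Z)-alkene. TiCl4 opens the epoxide to a cobalt-stabilised propargylic cation.
- The open chain comes from lithiated (trimethylsilyl)butadiyne and (Z)-hex-3-enal, then trans-reduction, Sharpless kinetic resolution (C14, C15), silylation and complexation. Ring order: cyclopentane (step 7), then oxirane (step 10).

Key step: step 7

Assumption: (Z)-hex-3-enal is made fresh from the stable alcohol because the commercial aldehyde is sold as a stabilised solution that an organolithium cannot tolerate; Co2(CO)6–alkyne clusters are written in SMILES as dicobaltatetrahedranes, and atom labels C1–C20 follow the target chain.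

Step 1
Reactants: 1 (Z)-hex-3-en-1-ol
Product: 2 (Z)-hex-3-enal
Conditions: Dess–Martin periodinane, NaHCO3, CH2Cl2, 0 °C to rt; filtered through silica and used at once as a cold solution
Reagents that add atoms: none
Why: The Dess–Martin oxidation runs close to neutral under bicarbonate buffering, so the β,γ-unsaturated aldehyde should form without migration of the Z alkene into conjugation.

Step 2
Reactants: 3 1,4-bis(trimethylsilyl)buta-1,3-diyne; 2 (Z)-hex-3-enal
Product: 5 rac-(7Z)-1-(trimethylsilyl)dec-7-ene-1,3-diyn-5-ol, via lithium 4-(trimethylsilyl)buta-1,3-diynide 4 (not isolated)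
Conditions: MeLi·LiBr (1 equiv), THF, 0 °C to rt; then 2, −78 °C; aq NH4Cl
Reagents that add atoms: none
Why: Methyllithium cleaves one C–Si bond (desilylative lithiation) and the lithium acetylide should add 1,2 to the aldehyde at −78 °C faster than it deprotonates the doubly activated α-position (acetylide addition to an aldehyde); C15 forms racemic and is resolved in step 4.

Step 3
Reactants: 5 rac-(7Z)-1-(trimethylsilyl)dec-7-ene-1,3-diyn-5-ol
Product: 6 rac-(3E,7Z)-1-(trimethylsilyl)deca-3,7-dien-1-yn-5-ol
Conditions: LiAlH4, THF, 0 °C to rt; then H2O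
Reagents that add atoms: none
Why: The aluminium alkoxide delivers hydride only to the neighbouring triple bond (trans-hydroalumination of a propargylic alcohol), which after protonolysis should give the E alkene and leave the silyl-capped alkyne and the remote Z alkene untouched.

Step 4
Reactants: 6 rac-(3E,7Z)-1-(trimethylsilyl)deca-3,7-dien-1-yn-5-ol
Product: 7 (1S,3Z)-1-{(2S,3S)-3-[(trimethylsilyl)ethynyl]oxiran-2-yl}hex-3-en-1-ol
Conditions: Ti(OiPr)4, L-(+)-diisopropyl tartrate, tBuOOH (0.55 equiv), 4 Å molecular sieves, CH2Cl2, −20 °C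
Reagents that add atoms: tert-butyl hydroperoxide, CC(C)(C)OO
Why: In the Sharpless kinetic resolution with the L-(+)-tartrate the (S)-alcohol should be epoxidised fast and on the face that gives the erythro (anti) epoxy alcohol, so C13 and C14 are set and C15 is resolved in one operation, while the homoallylic Z alkene reacts far more slowly and the (R)-alcohol is left behind and separated.

Step 5
Reactants: 7 (1S,3Z)-1-{(2S,3S)-3-[(trimethylsilyl)ethynyl]oxiran-2-yl}hex-3-en-1-ol
Product: 8 tert-butyldimethyl{[(1S,3Z)-1-{(2R,3S)-3-[(trimethylsilyl)ethynyl]oxiran-2-yl}hex-3-en-1-yl]oxy}silane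
Conditions: TBSCl, imidazole, DMF, rt
Reagents that add atoms: tert-butyldimethylsilyl chloride, CC(C)(C)[Si](C)(C)Cl
Why: Silylation of a secondary alcohol with a silyl chloride and imidazole is routine and spares the epoxide, and the silyl ether cannot act as a neighbouring group in step 7.

Step 6
Reactants: 8 tert-butyldimethyl{[(1S,3Z)-1-{(2R,3S)-3-[(trimethylsilyl)ethynyl]oxiran-2-yl}hex-3-en-1-yl]oxy}silane
Product: 9 hexacarbonyldicobalt complex of 8 (Co2(CO)6 cluster on C11≡C12)
Conditions: Co2(CO)8, CH2Cl2, rt
Reagents that add atoms: dicobalt octacarbonyl, O=C=[Co](=C=O)(=C=O)(=C=O)[Co](=C=O)(=C=O)(=C=O)=C=O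
Why: Dicobalt octacarbonyl complexes the alkyne with loss of two CO (alkyne–Co2(CO)6 cluster formation) under neutral conditions that touch neither the epoxide nor the alkene.

Step 7
Reactants: 9 hexacarbonyldicobalt complex of 8
Product: 10 hexacarbonyldicobalt complex of (1R,2R,3R,5S)-5-[(tert-butyldimethylsilyl)oxy]-3-[(1S)-1-chloropropyl]-2-[(trimethylsilyl)ethynyl]cyclopentan-1-ol
Conditions: TiCl4 (1.5 equiv), CH2Cl2, −78 to −40 °C; then H2O
Reagents that add atoms: titanium tetrachloride, Cl[Ti](Cl)(Cl)Cl
Why: Proposed new method: TiCl4 binds the oxirane oxygen and the cobalt cluster assists heterolysis of the propargylic C13–O bond, giving a Nicholas cation at C13 with a titanium alkoxide on C14; the (17Z)-alkene then adds to C13 through C17 while a chloride of the chlorotitanate is delivered to C18 on the opposite alkene face. The closest known reaction types are the intramolecular Nicholas reaction of tethered alkenes with halide capture at a tertiary centre and the Lewis-acid opening of Co2(CO)6-complexed alkynyl epoxides by internal nucleophiles; chloride capture at a secondary centre after attack by a 1,2-disubstituted alkene has no precedent. The cyclopentane C13–C14–C15–C16–C17 closes in the 5-exo-trig mode with respect to the alkene. C13 is set under Curtin–Hammett control, because the cation inverts faster than a weak π-nucleophile attacks it and the bulky Co2(CO)6 cluster should take the position trans to the C14 titanium alkoxide; C17 is set by the same cluster, which pushes the C18 branch to the opposite ring face (cis to O14 and O15); C18 follows from the anti addition across the Z alkene, which translates Z into the (17R,18S) relationship. The step needs 5-exo over 6-endo closure and chloride capture faster than proton loss, hydride shift or capture by O14: the first should be helped by the inductive pull of the C15 silyloxy group, which disfavours positive charge on C17, and by the bulk at C13, which prefers the alkene carbon C17 over the ethyl-bearing C18, and the second by the chloride-rich titanate held next to the cation at −78 °C.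

Step 8
Reactants: 10 hexacarbonyldicobalt complex of the chlorocyclopentanol
Product: 11 (1R,2R,3R,5S)-5-[(tert-butyldimethylsilyl)oxy]-3-[(1S)-1-chloropropyl]-2-[(trimethylsilyl)ethynyl]cyclopentan-1-ol
Conditions: (NH4)2Ce(NO3)6, acetone, −10 °C
Reagents that add atoms: none
Why: Oxidation of the cobalt cluster (oxidative decomplexation of a Nicholas product) should release the alkyne at low temperature without touching the alkyl chloride or the silyl groups.

Step 9
Reactants: 11 (1R,2R,3R,5S)-5-[(tert-butyldimethylsilyl)oxy]-3-[(1S)-1-chloropropyl]-2-[(trimethylsilyl)ethynyl]cyclopentan-1-ol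
Product: 12 (1S,2R,3R,4R)-4-[(1S)-1-chloropropyl]-3-ethynylcyclopentane-1,2-diol
Conditions: Bu4NF, THF, 0 °C to rt
Reagents that add atoms: none
Why: Fluoride cleaves the O–Si and the C(sp)–Si bond in one operation (fluoride desilylation), and a secondary alkyl chloride should survive it at this temperature.

Step 10
Reactants: 12 (1S,2R,3R,4R)-4-[(1S)-1-chloropropyl]-3-ethynylcyclopentane-1,2-diol
Product: 15 (1R,2R,3R,5S)-3-[(1S)-1-chloropropyl]-2-ethynyl-6-oxabicyclo[3.1.0]hexane, via cyclic methyl orthoacetate 13 (not isolated), via trans-bromo acetate 14 (not isolated)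
Conditions: MeC(OMe)3, pyridinium p-toluenesulfonate (cat.), CH2Cl2, rt; then AcBr, CH2Cl2, 0 °C to rt; then K2CO3, MeOH, rt
Reagents that add atoms: none
Why: The cis-diol is converted in one pot through its cyclic orthoacetate into the acetoxonium ion, which bromide opens with inversion, and base then closes the ring with a second inversion (acetoxonium/halohydrin ester route to epoxides), so the oxirane should end on the face the two hydroxyls occupied, and either regioisomer of the bromo acetate closes to the same epoxide.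

Step 11
Reactants: 16 methyl hex-5-ynoate; 17 1,4-dichlorobut-2-yne (4 equiv)
Product: 19 methyl 10-chlorodeca-5,8-diynoate, via 1-chloro-4-iodobut-2-yne 18 (not isolated)
Conditions: NaI (1 equiv), CuI, K2CO3, DMF, rt
Reagents that add atoms: none
Why: Copper-mediated coupling of a terminal alkyne with a propargylic halide after in situ Finkelstein exchange gives the skipped diyne, the excess of dihalide should hold back double coupling, and the ester is inert to the carbonate base.

Step 12
Reactants: 15 (1R,2R,3R,5S)-3-[(1S)-1-chloropropyl]-2-ethynyl-6-oxabicyclo[3.1.0]hexane; 19 methyl 10-chlorodeca-5,8-diynoate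
Product: 21 methyl 12-{(1R,2R,3R,5S)-3-[(1S)-1-chloropropyl]-6-oxabicyclo[3.1.0]hexan-2-yl}dodeca-5,8,11-triynoate, via methyl 10-iododeca-5,8-diynoate 20 (not isolated)
Conditions: NaI, CuI, Cs2CO3, DMF, rt
Reagents that add atoms: none
Why: The same copper acetylide–propargylic halide coupling forms the C10–C11 bond under mildly basic conditions that should spare the epoxide and the secondary chloride.

Step 13
Reactants: 21 methyl 12-{(1R,2R,3R,5S)-3-[(1S)-1-chloropropyl]-6-oxabicyclo[3.1.0]hexan-2-yl}dodeca-5,8,11-triynoate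
Product: 22 methyl (5Z,8Z,11Z)-12-{(1R,2S,3R,5S)-3-[(1S)-1-chloropropyl]-6-oxabicyclo[3.1.0]hexan-2-yl}dodeca-5,8,11-trienoate (CNP0141251.1)
Conditions: H2 (1 atm), Pd/CaCO3 poisoned with Pb(OAc)2, quinoline, EtOAc, rt
Reagents that add atoms: none
Why: Lindlar semihydrogenation adds H2 syn to each triple bond and the poisoned palladium should stop at the alkene, so the three alkynes become the (5Z,8Z,11Z)-triene while the epoxide and the alkyl chloride are inert.

Compound list
1 | (Z)-hex-3-en-1-ol | CC/C=C\CCO | starting material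
2 | (Z)-hex-3-enal | CC/C=C\CC=O | intermediate
3 | 1,4-bis(trimethylsilyl)buta-1,3-diyne | C[Si](C)(C)C#CC#C[Si](C)(C)C | starting material
4 | lithium 4-(trimethylsilyl)buta-1,3-diynide | [Li]C#CC#C[Si](C)(C)C | intermediate
5 | rac-(7Z)-1-(trimethylsilyl)dec-7-ene-1,3-diyn-5-ol | C[Si](C)(C)C#CC#CC(O)C/C=C\CC | intermediate
6 | rac-(3E,7Z)-1-(trimethylsilyl)deca-3,7-dien-1-yn-5-ol | C[Si](C)(C)C#C/C=C/C(O)C/C=C\CC | intermediate
7 | (1S,3Z)-1-{(2S,3S)-3-[(trimethylsilyl)ethynyl]oxiran-2-yl}hex-3-en-1-ol | C[Si](C)(C)C#C[C@@H]1O[C@H]1[C@@H](O)C/C=C\CC | intermediate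
8 | tert-butyldimethyl{[(1S,3Z)-1-{(2R,3S)-3-[(trimethylsilyl)ethynyl]oxiran-2-yl}hex-3-en-1-yl]oxy}silane | C[Si](C)(C)C#C[C@@H]1O[C@H]1[C@@H](O[Si](C)(C)C(C)(C)C)C/C=C\CC | intermediate
9 | hexacarbonyldicobalt complex of 8 (cluster on C11≡C12) | C[Si](C)(C)C12C3([C@@H]4O[C@H]4[C@@H](O[Si](C)(C)C(C)(C)C)C/C=C\CC)[Co]1(=C=O)(=C=O)(=C=O)[Co]23(=C=O)(=C=O)=C=O | intermediate
10 | hexacarbonyldicobalt complex of 11 (cluster on C11≡C12) | CC[C@H](Cl)[C@@H]1C[C@H](O[Si](C)(C)C(C)(C)C)[C@H](O)[C@H]1C23C4([Si](C)(C)C)[Co]2(=C=O)(=C=O)(=C=O)[Co]34(=C=O)(=C=O)=C=O | intermediate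
11 | (1R,2R,3R,5S)-5-[(tert-butyldimethylsilyl)oxy]-3-[(1S)-1-chloropropyl]-2-[(trimethylsilyl)ethynyl]cyclopentan-1-ol | CC[C@H](Cl)[C@@H]1C[C@H](O[Si](C)(C)C(C)(C)C)[C@H](O)[C@H]1C#C[Si](C)(C)C | intermediate
12 | (1S,2R,3R,4R)-4-[(1S)-1-chloropropyl]-3-ethynylcyclopentane-1,2-diol | CC[C@H](Cl)[C@@H]1C[C@H](O)[C@H](O)[C@H]1C#C | intermediate
13 | cyclic methyl orthoacetate of 12 (2-methoxy-2-methyl-1,3-dioxolane cis-fused at C14/C15, orthoester carbon as a mixture) | CC[C@H](Cl)[C@@H]1C[C@@H]2OC(C)(OC)O[C@@H]2[C@H]1C#C | intermediate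
14 | trans-bromo acetate of 12 (acetate on C14 with retention, bromide on C15 with inversion) | CC[C@H](Cl)[C@@H]1C[C@@H](Br)[C@H](OC(C)=O)[C@H]1C#C | intermediate
15 | (1R,2R,3R,5S)-3-[(1S)-1-chloropropyl]-2-ethynyl-6-oxabicyclo[3.1.0]hexane | CC[C@H](Cl)[C@@H]1C[C@@H]2O[C@@H]2[C@H]1C#C | intermediate
16 | methyl hex-5-ynoate | C#CCCCC(=O)OC | starting material
17 | 1,4-dichlorobut-2-yne | ClCC#CCCl | starting material
18 | 1-chloro-4-iodobut-2-yne | ClCC#CCI | intermediate
19 | methyl 10-chlorodeca-5,8-diynoate | ClCC#CCC#CCCCC(=O)OC | intermediate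
20 | methyl 10-iododeca-5,8-diynoate | ICC#CCC#CCCCC(=O)OC | intermediate
21 | methyl 12-{(1R,2R,3R,5S)-3-[(1S)-1-chloropropyl]-6-oxabicyclo[3.1.0]hexan-2-yl}dodeca-5,8,11-triynoate | CC[C@H](Cl)[C@@H]1C[C@@H]2O[C@@H]2[C@H]1C#CCC#CCC#CCCCC(=O)OC | intermediate
22 | methyl (5Z,8Z,11Z)-12-{(1R,2S,3R,5S)-3-[(1S)-1-chloropropyl]-6-oxabicyclo[3.1.0]hexan-2-yl}dodeca-5,8,11-trienoate | CC[C@H](Cl)[C@@H]1C[C@@H]2O[C@@H]2[C@H]1/C=C\C/C=C\C/C=C\CCCC(=O)OC | target

Total step count: 13 (12 in the main line, 1 for the C1–C10 halide).
Longest linear sequence: 12 steps (steps 1–10, 12 and 13).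

Steps most likely to fail

1. Step 7 (proposed new method). Possible failures are closure through C18 to a six-membered ring, termination by proton loss or by the C14 alkoxide instead of chloride, decay of the cation before the weakly nucleophilic alkene attacks, or poor face selection at C13 and C17. The fallback replaces chloride capture by a silicon-terminated closure of known type and brings in chlorine afterwards by substitution; it sets out from 9 and comes back at 12.
   - Cross-metathesis of 9 with allyltrimethylsilane (second-generation Grubbs catalyst, CH2Cl2, 40 °C; the cobalt cluster masks the alkyne) should give the allylsilane complex F1.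
   - BF3·OEt2 at −78 °C should open the complexed epoxide and the allylsilane should close the ring through C17 with loss of silicon (allylsilane-terminated intramolecular Nicholas reaction, 5-exo, regiochemistry fixed by the β-silicon effect) to give the vinylcyclopentanol complex F2.
   - (NH4)2Ce(NO3)6 should release the vinyl alkyne F3, and TBSOTf with 2,6-lutidine should give the bis-silyl ether F4.
   - OsO4/NaIO4 should cleave the vinyl group to the aldehyde F5.
   - Et2Zn with a catalytic chiral amino alcohol, the ligand antipode chosen for reagent control, should give the (18R)-carbinol F6.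
   - An Appel reaction (PPh3, CCl4) should give, with inversion, the (18S)-chloride F7, and Bu4NF then leads to 12.

2. Step 13. Possible failures are over-reduction or incomplete reduction when three alkynes must be semihydrogenated at once, and loss of the air- and base-sensitive skipped triyne on handling. The fallback carries two of the Z alkenes into the coupling partner so that only one alkyne is left to reduce; it sets out from 16 (and uses 15) and comes back at 22.
   - Coupling of 16 with 4-chlorobut-2-yn-1-ol (CuI, NaI, K2CO3, DMF) should give methyl 10-hydroxydeca-5,8-diynoate F8.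
   - Semihydrogenation of this simple diyne over nickel boride (Ni2B from Ni(OAc)2 and NaBH4, ethylenediamine, H2) should give methyl (5Z,8Z)-10-hydroxydeca-5,8-dienoate F9.
   - An Appel bromination (CBr4, PPh3) should give methyl (5Z,8Z)-10-bromodeca-5,8-dienoate F10.
   - Copper-mediated coupling of this allylic bromide with 15 (CuI, NaI, K2CO3, DMF) should give the dienyne ester F11.
   - A single semihydrogenation (Pd/CaCO3 poisoned with Pb(OAc)2, quinoline, H2) should then give 22.

3. Step 4. Possible failures are slow epoxidation of the electron-poor enyne alkene, so that the resolution stops short and enantiomeric purity or erythro selectivity erodes; half of the material is lost by design in any case. The fallback sets C15 first by asymmetric reduction and then uses a matched epoxidation; it sets out from 5 and comes back at 7.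
   - Dess–Martin oxidation of 5 should give the ynone F12.
   - Noyori asymmetric transfer hydrogenation (preformed Ru[(S,S)-TsDPEN](p-cymene) amido complex, iPrOH, rt, no added base) should give the (S)-diynol F13.
   - LiAlH4 as in step 3 should give the (S)-enynol F14.
   - Sharpless epoxidation with Ti(OiPr)4, L-(+)-diisopropyl tartrate and a full equivalent of tBuOOH, now the matched case, should give 7 from all of the material.

Further compounds
F1 | step 7 | hexacarbonyldicobalt complex of tert-butyldimethyl{[(1S,3E)-5-(trimethylsilyl)-1-{(2R,3S)-3-[(trimethylsilyl)ethynyl]oxiran-2-yl}pent-3-en-1-yl]oxy}silane | C[Si](C)(C)C12C3([C@@H]4O[C@H]4[C@@H](O[Si](C)(C)C(C)(C)C)C/C=C/C[Si](C)(C)C)[Co]1(=C=O)(=C=O)(=C=O)[Co]23(=C=O)(=C=O)=C=O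
F2 | step 7 | hexacarbonyldicobalt complex of the 3-ethenyl analogue of 11 (vinyl on C17 in place of 1-chloropropyl) | C=C[C@@H]1C[C@H](O[Si](C)(C)C(C)(C)C)[C@H](O)[C@H]1C23C4([Si](C)(C)C)[Co]2(=C=O)(=C=O)(=C=O)[Co]34(=C=O)(=C=O)=C=O
F3 | step 7 | 5-[(tert-butyldimethylsilyl)oxy]-3-ethenyl-2-[(trimethylsilyl)ethynyl]cyclopentan-1-ol (ring configuration as in 11) | C=C[C@@H]1C[C@H](O[Si](C)(C)C(C)(C)C)[C@H](O)[C@H]1C#C[Si](C)(C)C
F4 | step 7 | bis(tert-butyldimethylsilyl) ether of the 3-ethenyl-2-[(trimethylsilyl)ethynyl]cyclopentane-1,5-diol | C=C[C@@H]1C[C@H](O[Si](C)(C)C(C)(C)C)[C@H](O[Si](C)(C)C(C)(C)C)[C@H]1C#C[Si](C)(C)C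
F5 | step 7 | 3,4-bis[(tert-butyldimethylsilyl)oxy]-2-[(trimethylsilyl)ethynyl]cyclopentane-1-carbaldehyde (aldehyde carbon is C18) | O=C[C@@H]1C[C@H](O[Si](C)(C)C(C)(C)C)[C@H](O[Si](C)(C)C(C)(C)C)[C@H]1C#C[Si](C)(C)C
F6 | step 7 | (1R)-1-{3,4-bis[(tert-butyldimethylsilyl)oxy]-2-[(trimethylsilyl)ethynyl]cyclopentyl}propan-1-ol | CC[C@@H](O)[C@@H]1C[C@H](O[Si](C)(C)C(C)(C)C)[C@H](O[Si](C)(C)C(C)(C)C)[C@H]1C#C[Si](C)(C)C
F7 | step 7 | bis(tert-butyldimethylsilyl) ether of 12 carrying the C-trimethylsilyl alkyne, (1S)-1-chloropropyl on C17 | CC[C@H](Cl)[C@@H]1C[C@H](O[Si](C)(C)C(C)(C)C)[C@H](O[Si](C)(C)C(C)(C)C)[C@H]1C#C[Si](C)(C)C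
F8 | step 13 | methyl 10-hydroxydeca-5,8-diynoate | OCC#CCC#CCCCC(=O)OC
F9 | step 13 | methyl (5Z,8Z)-10-hydroxydeca-5,8-dienoate | OC/C=C\C/C=C\CCCC(=O)OC
F10 | step 13 | methyl (5Z,8Z)-10-bromodeca-5,8-dienoate | BrC/C=C\C/C=C\CCCC(=O)OC
F11 | step 13 | methyl (5Z,8Z)-12-{(1R,2R,3R,5S)-3-[(1S)-1-chloropropyl]-6-oxabicyclo[3.1.0]hexan-2-yl}dodeca-5,8-dien-11-ynoate | CC[C@H](Cl)[C@@H]1C[C@@H]2O[C@@H]2[C@H]1C#CC/C=C\C/C=C\CCCC(=O)OC
F12 | step 4 | (7Z)-1-(trimethylsilyl)dec-7-ene-1,3-diyn-5-one | C[Si](C)(C)C#CC#CC(=O)C/C=C\CC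
F13 | step 4 | (5S,7Z)-1-(trimethylsilyl)dec-7-ene-1,3-diyn-5-ol | C[Si](C)(C)C#CC#C[C@@H](O)C/C=C\CC
F14 | step 4 | (3E,5S,7Z)-1-(trimethylsilyl)deca-3,7-dien-1-yn-5-ol | C[Si](C)(C)C#C/C=C/[C@@H](O)C/C=C\CC
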